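The ring atoms are C1 (quaternary epoxide carbon carrying C7H2OBz), C2 (CHOH), C3 (CHOBz), C4=C5 and C6 (epoxide CH). The cyclohexene ring is disconnected at C3–C4 and C1–C6. If C1 is carried as an exocyclic methylene carbon (C1=C7), both bonds are alkenyl–carbinol bonds, so one chromium-mediated double Nozaki–Hiyama–Kishi coupling unites two open-chain halo-aldehydes, (S)-3-bromo-2-silyloxybut-3-enal and (Z)-3-iodoacrolein, head to tail and closes the carbocycle in a single operation. The C6 oxygen is then relayed to C7 as a benzoate by allylic transposition, which gives the C1=C6/C4=C5 diene, and the C2 hydroxyl directs the final epoxidation of C1=C6 to the oxirane ring.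

Key step: step 6

Remark: (R)-but-3-ene-1,2-diol and ethyl (Z)-3-iodoprop-2-enoate are taken as commercial; 10 and 11 are carried as both epimers at C6 (hence no wedge there in their SMILES), because that centre becomes sp2 in step 8.

Step 1
Reactants: 1 (R)-but-3-ene-1,2-diol
Product: 2 (R)-3,4-bis[(tert-butyldimethylsilyl)oxy]but-1-ene
Conditions: TBSCl, imidazole, DMF, rt
Reagents that add atoms: tert-butyldimethylsilyl chloride, CC(C)(C)[Si](C)(C)Cl
Why: Imidazole-promoted silyl ether formation protects both hydroxyls so that the alkene can be brominated and one silyl ether later removed selectively; the stereocentre is not involved.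

Step 2
Reactants: 2 (R)-3,4-bis[(tert-butyldimethylsilyl)oxy]but-1-ene
Product: 4 (S)-2-bromo-3,4-bis[(tert-butyldimethylsilyl)oxy]but-1-ene, via vicinal dibromide 3 (not isolated)
Conditions: Br2, CH2Cl2, −78 °C; then DBU, DMF, rt
Reagents that add atoms: bromine, BrBr
Why: Electrophilic bromination of the terminal alkene followed by DBU-mediated dehydrobromination (E2) removes the more acidic internal C–H, which is flanked by bromine and the oxygen-bearing carbon, and so should give the 2-bromo-1-alkene regioselectively without touching the stereocentre.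

Step 3
Reactants: 4 (S)-2-bromo-3,4-bis[(tert-butyldimethylsilyl)oxy]but-1-ene
Product: 5 (S)-3-bromo-2-[(tert-butyldimethylsilyl)oxy]but-3-en-1-ol
Conditions: HF·pyridine, pyridine, THF, 0 °C
Reagents that add atoms: none
Why: Pyridine-buffered HF cleaves the less hindered primary silyl ether much faster than the secondary one (selective desilylation), freeing only the alcohol that is to be oxidised.

Step 4
Reactants: 5 (S)-3-bromo-2-[(tert-butyldimethylsilyl)oxy]but-3-en-1-ol
Product: 6 (S)-3-bromo-2-[(tert-butyldimethylsilyl)oxy]but-3-enal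
Conditions: Dess–Martin periodinane, NaHCO3, CH2Cl2, 0 °C to rt
Reagents that add atoms: none
Why: Buffered Dess–Martin oxidation converts the primary alcohol into the aldehyde under non-basic conditions, which should avoid epimerisation of the α-silyloxy centre and migration of the alkene; the aldehyde is used at once.

Step 5
Reactants: 7 ethyl (Z)-3-iodoprop-2-enoate
Product: 8 (Z)-3-iodoprop-2-enal
Conditions: iBu2AlH (1.05 equiv), CH2Cl2, −78 °C
Reagents that add atoms: none
Why: Partial ester reduction with iBu2AlH at −78 °C stops at the tetrahedral aluminium hemiacetal, which gives the aldehyde on work-up with the Z alkene intact; the solution is used at once because the Z enal isomerises on standing.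

Step 6
Reactants: 6 (S)-3-bromo-2-[(tert-butyldimethylsilyl)oxy]but-3-enal; 8 (Z)-3-iodoprop-2-enal
Product: 10 (4S,5R)-5-[(tert-butyldimethylsilyl)oxy]-6-methylidenecyclohex-2-ene-1,4-diol (both C1 epimers), via acyclic hydroxy enal 9 (not isolated)
Conditions: CrCl2 (8 equiv), NiCl2 (2 mol %), DMSO–THF, rt; 8 added slowly to dilute 6
Reagents that add atoms: none
Why: NiCl2 is reduced by CrCl2 to zerovalent nickel, which inserts first into the reactive C–I bond of 8; transmetalation to trivalent chromium gives a Z-alkenylchromium that adds to the more electrophilic α-silyloxy aldehyde of 6 and forms C3–C4, and slower insertion into the alkenyl bromide of 9 then lets the second alkenylchromium add 1,2 to the enal carbonyl and form C1–C6. The closest known reaction type is the Nozaki–Hiyama–Kishi coupling of alkenyl halides with aldehydes, run here once between the two components and once within the adduct. The carbocycle closes in the 6-exo-trig mode (attack of the ring carbon C1 on the exocyclic C=O of C6), which the retained Z geometry of C4=C5 makes possible. The new centre C3 is set by the silyloxy-bearing centre C2 through a polar Felkin–Anh transition state (3,4-anti, that is cis on the ring); the new centre C6 is not controlled and need not be, since it becomes sp2 in step 8. The step needs cross- over self-coupling: the iodide should react before the bromide and the α-oxygenated aldehyde before the conjugated one, and 8 is added slowly to dilute 6, so that only the matched pair meets intermolecularly and the mismatched pair is left to react within one molecule.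

Step 7
Reactants: 10 (4S,5R)-5-[(tert-butyldimethylsilyl)oxy]-6-methylidenecyclohex-2-ene-1,4-diol (both C1 epimers)
Product: 11 (4R,5R)-5-[(tert-butyldimethylsilyl)oxy]-6-methylidenecyclohex-2-ene-1,4-diyl dibenzoate (both C1 epimers)
Conditions: PhCO2H, PPh3, DIAD, THF, 0 °C to rt
Reagents that add atoms: benzoic acid, O=C(O)c1ccccc1
Why: Double Mitsunobu esterification: SN2 displacement with inversion at the mono-allylic carbinol C3 sets the trans relationship to the C2 silyloxy group, while the doubly allylic carbinol C6 is esterified by SN2 or SN2′ attack, and both of these outcomes converge in step 8.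

Step 8
Reactants: 11 (4R,5R)-5-[(tert-butyldimethylsilyl)oxy]-6-methylidenecyclohex-2-ene-1,4-diyl dibenzoate (both C1 epimers)
Product: 12 [(5R,6R)-5-(benzoyloxy)-6-[(tert-butyldimethylsilyl)oxy]cyclohexa-1,3-dien-1-yl]methyl benzoate
Conditions: Pd(PPh3)4 (5 mol %), THF, rt
Reagents that add atoms: none
Why: Zerovalent palladium ionises the doubly allylic benzoate to a π-allyl complex and the benzoate ion returns at the unhindered exocyclic terminus C7, the endocyclic conjugated diene with a primary ester being the thermodynamic product (palladium-catalysed 1,3-transposition of an allylic ester); C6 becomes sp2, so both epimers of 11 converge.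

Step 9
Reactants: 12 [(5R,6R)-5-(benzoyloxy)-6-[(tert-butyldimethylsilyl)oxy]cyclohexa-1,3-dien-1-yl]methyl benzoate
Product: 13 [(5R,6R)-5-(benzoyloxy)-6-hydroxycyclohexa-1,3-dien-1-yl]methyl benzoate
Conditions: HF·pyridine, pyridine, THF, 0 °C to rt
Reagents that add atoms: none
Why: Desilylation with the mildly acidic fluoride source frees the C2 hydroxyl without the basic conditions that would promote benzoyl migration from O3 to O2 or loss of benzoic acid with aromatisation.

Step 10
Reactants: 13 [(5R,6R)-5-(benzoyloxy)-6-hydroxycyclohexa-1,3-dien-1-yl]methyl benzoate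
Product: 14 [(1S,2S,3R,6R)-3-(benzoyloxy)-2-hydroxy-7-oxabicyclo[4.1.0]hept-4-en-1-yl]methyl benzoate (target)
Conditions: VO(acac)2 (5 mol %), t-BuOOH, CH2Cl2, 0 °C
Reagents that add atoms: tert-butyl hydroperoxide, CC(C)(C)OO
Why: Vanadium-catalysed hydroxyl-directed epoxidation should oxidise only the allylic-alcohol alkene C1=C6, which is also the more substituted one, and deliver the oxygen on the face of the C2 hydroxyl, so C1 and C6 are set cis to O2 and anti to the C3 benzoate as in the target.

Compound list
1 | (R)-but-3-ene-1,2-diol | C=C[C@@H](O)CO | starting material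
2 | (R)-3,4-bis[(tert-butyldimethylsilyl)oxy]but-1-ene | C=C[C@@H](O[Si](C)(C)C(C)(C)C)CO[Si](C)(C)C(C)(C)C | intermediate
3 | (3S)-1,2-dibromo-3,4-bis[(tert-butyldimethylsilyl)oxy]butane (both C2 epimers) | BrCC(Br)[C@@H](O[Si](C)(C)C(C)(C)C)CO[Si](C)(C)C(C)(C)C | intermediate (not isolated)
4 | (S)-2-bromo-3,4-bis[(tert-butyldimethylsilyl)oxy]but-1-ene | C=C(Br)[C@@H](O[Si](C)(C)C(C)(C)C)CO[Si](C)(C)C(C)(C)C | intermediate
5 | (S)-3-bromo-2-[(tert-butyldimethylsilyl)oxy]but-3-en-1-ol | C=C(Br)[C@@H](O[Si](C)(C)C(C)(C)C)CO | intermediate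
6 | (S)-3-bromo-2-[(tert-butyldimethylsilyl)oxy]but-3-enal | C=C(Br)[C@@H](O[Si](C)(C)C(C)(C)C)C=O | intermediate
7 | ethyl (Z)-3-iodoprop-2-enoate | CCOC(=O)/C=C\I | starting material
8 | (Z)-3-iodoprop-2-enal | O=C/C=C\I | intermediate
9 | (2Z,4S,5S)-6-bromo-5-[(tert-butyldimethylsilyl)oxy]-4-hydroxyhepta-2,6-dienal (present as its chromium alkoxide) | C=C(Br)[C@@H](O[Si](C)(C)C(C)(C)C)[C@@H](O)/C=C\C=O | intermediate (not isolated)
10 | (4S,5R)-5-[(tert-butyldimethylsilyl)oxy]-6-methylidenecyclohex-2-ene-1,4-diol (both C1 epimers; O4 and O5 cis) | C=C1[C@@H](O[Si](C)(C)C(C)(C)C)[C@@H](O)C=CC1O | intermediate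
11 | (4R,5R)-5-[(tert-butyldimethylsilyl)oxy]-6-methylidenecyclohex-2-ene-1,4-diyl dibenzoate (both C1 epimers; O4 and O5 trans) | C=C1[C@@H](O[Si](C)(C)C(C)(C)C)[C@H](OC(=O)c2ccccc2)C=CC1OC(=O)c1ccccc1 | intermediate
12 | [(5R,6R)-5-(benzoyloxy)-6-[(tert-butyldimethylsilyl)oxy]cyclohexa-1,3-dien-1-yl]methyl benzoate | O=C(OCC1=CC=C[C@@H](OC(=O)c2ccccc2)[C@@H]1O[Si](C)(C)C(C)(C)C)c1ccccc1 | intermediate
13 | [(5R,6R)-5-(benzoyloxy)-6-hydroxycyclohexa-1,3-dien-1-yl]methyl benzoate | O=C(OCC1=CC=C[C@@H](OC(=O)c2ccccc2)[C@@H]1O)c1ccccc1 | intermediate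
14 | [(1S,2S,3R,6R)-3-(benzoyloxy)-2-hydroxy-7-oxabicyclo[4.1.0]hept-4-en-1-yl]methyl benzoate | O=C(OC[C@@]12O[C@@H]1C=C[C@@H](OC(=O)c1ccccc1)[C@@H]2O)c1ccccc1 | target

Total step count: 10. Longest linear sequence: 9 steps (steps 1–4 and 6–10, from 1 to 14).

Steps most likely to fail

Step 6. The iodo-enal may couple with itself or oligomerise, 8 may isomerise from Z to E before coupling (the E adduct cannot ring-close), and facial selectivity at C3 may be poor. The fallback does the two couplings separately with the enal masked; it sets out from 6 and 8 and comes back at 11. Compound 8 is converted with HC(OEt)3 and catalytic NH4NO3 in EtOH into its acetal (Z)-3,3-diethoxy-1-iodoprop-1-ene F1. Intermolecular CrCl2/NiCl2 coupling of F1 with 6 should give the anti allylic alcohol (3S,4S,5Z)-2-bromo-3-[(tert-butyldimethylsilyl)oxy]-7,7-diethoxyhepta-1,5-dien-4-ol F2. A single Mitsunobu inversion with benzoic acid gives (3S,4R,5Z)-2-bromo-3-[(tert-butyldimethylsilyl)oxy]-7,7-diethoxyhepta-1,5-dien-4-yl benzoate F3. Mild hydrolysis (oxalic acid on wet silica) frees the enal (2Z,4R,5S)-6-bromo-5-[(tert-butyldimethylsilyl)oxy]-1-oxohepta-2,6-dien-4-yl benzoate F4. Intramolecular CrCl2/NiCl2 coupling at high dilution closes the ring to (1R,6R)-6-[(tert-butyldimethylsilyl)oxy]-4-hydroxy-5-methylidenecyclohex-2-en-1-yl benzoate F5, and benzoylation (BzCl, pyridine, DMAP) gives 11. If the syn adduct should predominate in either variant, plain benzoylation replaces the Mitsunobu step.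

Step 7. The doubly allylic carbinol may ionise and scramble or eliminate under activation, and inversion at C3 may be incomplete because of competing SN2′ attack. The fallback separates the two hydroxyls first; it sets out from 10 and comes back at 12. Catalytic Ph3SiOReO3 in Et2O at −50 °C transposes only the doubly allylic hydroxyl and should give (1S,6R)-6-[(tert-butyldimethylsilyl)oxy]-5-(hydroxymethyl)cyclohexa-2,4-dien-1-ol F6. Selective benzoylation of the primary hydroxyl (BzCl, 2,4,6-collidine, −78 °C) gives [(5S,6R)-6-[(tert-butyldimethylsilyl)oxy]-5-hydroxycyclohexa-1,3-dien-1-yl]methyl benzoate F7. A single Mitsunobu inversion of the remaining secondary alcohol with benzoic acid gives 12.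

Step 8. Zerovalent palladium may also ionise the C3 benzoate, with loss of configuration there, or the π-allyl complex may undergo β-hydride elimination followed by aromatisation. The fallback uses a halide relay without a transition metal; it sets out from 11 and comes back at 12. MgBr2·OEt2 in CH2Cl2 at −20 °C ionises only the doubly allylic benzoate, and bromide is captured at the primary terminus to give (1R,6R)-5-(bromomethyl)-6-[(tert-butyldimethylsilyl)oxy]cyclohexa-2,4-dien-1-yl benzoate F8. SN2 displacement with PhCO2Cs in DMF gives 12.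

Further compounds
F1 | step 6 | (Z)-3,3-diethoxy-1-iodoprop-1-ene | CCOC(OCC)/C=C\I
F2 | step 6 | (3S,4S,5Z)-2-bromo-3-[(tert-butyldimethylsilyl)oxy]-7,7-diethoxyhepta-1,5-dien-4-ol | C=C(Br)[C@@H](O[Si](C)(C)C(C)(C)C)[C@@H](O)/C=C\C(OCC)OCC
F3 | step 6 | (3S,4R,5Z)-2-bromo-3-[(tert-butyldimethylsilyl)oxy]-7,7-diethoxyhepta-1,5-dien-4-yl benzoate | C=C(Br)[C@@H](O[Si](C)(C)C(C)(C)C)[C@H](OC(=O)c1ccccc1)/C=C\C(OCC)OCC
F4 | step 6 | (2Z,4R,5S)-6-bromo-5-[(tert-butyldimethylsilyl)oxy]-1-oxohepta-2,6-dien-4-yl benzoate | C=C(Br)[C@@H](O[Si](C)(C)C(C)(C)C)[C@H](OC(=O)c1ccccc1)/C=C\C=O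
F5 | step 6 | (1R,6R)-6-[(tert-butyldimethylsilyl)oxy]-4-hydroxy-5-methylidenecyclohex-2-en-1-yl benzoate (both C4 epimers) | C=C1[C@@H](O[Si](C)(C)C(C)(C)C)[C@H](OC(=O)c2ccccc2)C=CC1O
F6 | step 7 | (1S,6R)-6-[(tert-butyldimethylsilyl)oxy]-5-(hydroxymethyl)cyclohexa-2,4-dien-1-ol | OCC1=CC=C[C@H](O)[C@@H]1O[Si](C)(C)C(C)(C)C
F7 | step 7 | [(5S,6R)-6-[(tert-butyldimethylsilyl)oxy]-5-hydroxycyclohexa-1,3-dien-1-yl]methyl benzoate | O=C(OCC1=CC=C[C@H](O)[C@@H]1O[Si](C)(C)C(C)(C)C)c1ccccc1
F8 | step 8 | (1R,6R)-5-(bromomethyl)-6-[(tert-butyldimethylsilyl)oxy]cyclohexa-2,4-dien-1-yl benzoate | BrCC1=CC=C[C@@H](OC(=O)c2ccccc2)[C@@H]1O[Si](C)(C)C(C)(C)C
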